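The rate constants are invented; the run is a simulation.

Before you ask what a neighbouring flask with 65 mM of coupling partner gives, take the flask with 26.0 mM and count how often each of its clocks turns over in the run.

substrate 20 mM; coupling partner 26.0 mM (fed, over 3.0 min); time 2.5 h; the fed solution adds 0.20 times the starting volume

    substrate ⇌ intermediate A (K1 = 0.50, k1 = 0.0270 /s)
    substrate ⇌ intermediate B (K2 = 0.386, k2 = 0.00444 /s)
    coupling partner + intermediate A ⇌ target (K3 = 418 /M, k3 = 0.330 /M/s)
    substrate ⇌ dormant form (K4 = 0.83, k4 = 0.00146 /s)

- charges are per starting volume, the dose included; the dosed solution carries all of it
- what has gone from substrate into another species counts as reacted, even if it can come back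
- run time (flask): 2.5 h

- conversion of substrate at 2.5 h
- amount of target at 2.5 h, in percent of the substrate charged

Climb the ladder of half-lives in the flask. Substrate and intermediate A relax against each other in 0.143 min, and intermediate B joins them in 0.725 min, later. Coupling then takes up intermediate A with a forward half-life of 1.3 min, reckoned at the full charge, while the feed runs for 3.0 min and the dormant form relaxes in 3.59 min. The top rung is the way back of the coupling step: target falls apart with a half-life of 14.6 min, slower than every other clock, and no concentration enters it. The run holds 10.3 of these, so I expect the flask to stand at its balance by the end.

I therefore reckon the flask as a balance, after dilution to 16.7 mM of substrate and 21.7 mM of coupling partner. Substrate, intermediate A, intermediate B and the dormant form make one uncoupled pool, a pre-equilibrium, and the pool is 2.72 times its free substrate. Define the capture constant as the coupling equilibrium constant times the share of the pool in intermediate A: it is 77.0 /M, and [target]/[pool] = capture constant × [coupling partner]. Coupling draws both free amounts down by [target], so the quadratic gives target at 50.5% of the substrate charged and conversion at 81.8%.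

The forecast gives 81.8% and 50.5%, holding that “the flask should be at full equilibrium”. The simulation gives 81.8% and 50.5%. Neither the drawn-out feed nor a run to 25.0 h moves the conversion.

In the flask at 2.50 h, the free coupling partner, 61% of its charge, is 13.3 mM. The capture constant turns that into a target-to-pool ratio of 1.02, and the simulated amounts give 1.02. The neighbour has 3.25 equiv of coupling partner, and its back half-life is the same 14.6 min. Its partner dilutes to 54.2 mM, and the same capture constant puts its target at 76.1%. The neighbour's run stands at 76.1% of the substrate charged.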